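**Plan**

1. Locants used below (drimane style): ring A = C1, C2, C3 (carbinol), C4 (gem-dimethyl), C5 (ring-fusion CH), C10 (ring-fusion sp2 carbon, double bond to C1); ring B = C5, C6, C7, C8 (CHMe), C9 (quaternary: Me and C11H2–aryl), C10.
2. Retrosynthetic cuts in order: the aryl C–CHO bond (the des-formyl arene is locally symmetric, so only one site exists); then C4–C5 together with one C1–H bond, which opens ring A to an (S)-2,2-dimethyloxirane (C3/C4) tethered through C2–C1 to a C5=C10 alkene of ring B; then C10–C1 (enol triflate plus homoprenyl Grignard reagent); then C9–C11 and C8–CH3 (conjugate addition/benzylation of 2-methylcyclohex-2-enone).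
3. Enabling feature: ring A is a cyclohexene in which the C3 carbinol sits beside the gem-dimethyl C4, C4 is bonded to the ring-fusion methine C5, and the C1=C10 double bond starts at the other ring-fusion carbon. This is the imprint of an oxirane-derived C4 radical adding 6-endo to a C5=C10 alkene, followed by loss of a hydrogen from C1.
4. Forward order: the arene is bought and kept symmetric; ring B comes from the cyclohexenone and is carried throughout; ring A is closed last by a titanocene radical cyclization; deprotection and formylation finish.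
5. Stereochemistry: C8 by ligand-controlled conjugate addition; C9 by enolate benzylation anti to the C8 methyl; C3 by reagent-controlled Shi epoxidation; C5 in the key step through a chair transition state (relay from C3, reinforced by C9).

Key step: step 9

Assumption: the open hydroxy-aldehyde as drawn is taken as the target; a lactol ring tautomer in equilibrium with it is the same compound.
Abbreviation: Ar = 4-({[tert-butyl(dimethyl)silyl]oxy}methyl)-2,6-bis(methoxymethoxy)phenyl.

**Route**

Step 1
Reactants: 1 3,5-dihydroxybenzyl alcohol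
Product: 2 [3,5-bis(methoxymethoxy)phenyl]methanol
Conditions: MOMCl (2.2 equiv), K2CO3, acetone, 0 °C to rt
Reagents that add atoms: chloromethyl methyl ether (MOMCl), COCCl
Why: Williamson-type O-alkylation: carbonate deprotonates only the two phenols, which are far more acidic than the benzylic alcohol, so the phenoxides alone capture MOMCl.

Step 2
Reactants: 2 [3,5-bis(methoxymethoxy)phenyl]methanol
Product: 3 tert-butyl{[3,5-bis(methoxymethoxy)phenyl]methoxy}dimethylsilane
Conditions: TBSCl, imidazole, DMF, rt
Reagents that add atoms: tert-butyldimethylsilyl chloride, CC(C)(C)[Si](C)(C)Cl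
Why: Standard imidazole-promoted silylation of the only free (primary) hydroxyl gives a benzylic ether that tolerates the organometallic steps ahead.

Step 3
Reactants: 3 tert-butyl{[3,5-bis(methoxymethoxy)phenyl]methoxy}dimethylsilane
Product: 6 ArCH2OH {[4-({[tert-butyl(dimethyl)silyl]oxy}methyl)-2,6-bis(methoxymethoxy)phenyl]methanol}, via the aryllithium 4 (not isolated), via the benzaldehyde 5 (not isolated)
Conditions: n-BuLi, THF, 0 °C; DMF, 0 °C; then MeOH, NaBH4, 0 °C
Reagents that add atoms: N,N-dimethylformamide, CN(C)C=O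
Why: Directed ortho-metalation: the carbon between the two OMOM groups is the only one with two cooperating directors and is lithiated selectively, the aryllithium is formylated by DMF, and the aldehyde set free by methanol is reduced in the same flask by borohydride.

Step 4
Reactants: 6 ArCH2OH
Product: 7 ArCH2Br {[4-(bromomethyl)-3,5-bis(methoxymethoxy)phenyl]methoxy}(tert-butyl)dimethylsilane
Conditions: CBr4, PPh3, 2,6-lutidine, CH2Cl2, −20 to 0 °C; used at once
Reagents that add atoms: carbon tetrabromide, BrC(Br)(Br)Br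
Why: Appel bromination runs under neutral conditions through the alkoxyphosphonium bromide, so the acid-labile MOM and silyl ethers survive and the reactive electron-rich benzylic bromide is obtained without free HBr.

Step 5
Reactants: 8 2-methylcyclohex-2-en-1-one; 7 ArCH2Br
Product: 10 (2S,3R)-2-(Ar-methyl)-2,3-dimethylcyclohexan-1-one, via the magnesium enolate 9 (not isolated)
Conditions: MeMgBr, CuBr·SMe2 (5 mol %), chiral TADDOL-derived phosphine–phosphite ligand (6 mol %, the enantiomer that gives the 3R enolate), 2-MeTHF, −78 °C; then 7, HMPA, −78 °C to rt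
Reagents that add atoms: methylmagnesium bromide, C[Mg]Br
Why: Copper-catalysed asymmetric conjugate addition of the Grignard reagent sets C8 (R) under ligand control and gives the regiodefined tetrasubstituted magnesium enolate, which is C-benzylated by the highly SN2-active bromide on the face anti to the new β-methyl group (tandem conjugate addition–enolate alkylation), so the C9 quaternary centre (S) arises with the two methyl groups cis.

Step 6
Reactants: 10 (2S,3R)-2-(Ar-methyl)-2,3-dimethylcyclohexan-1-one
Product: 12 (5R,6S)-6-(Ar-methyl)-5,6-dimethylcyclohex-1-en-1-yl trifluoromethanesulfonate, via the potassium enolate 11 (not isolated)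
Conditions: KN(SiMe3)2, THF, −78 °C; PhNTf2, −78 to 0 °C
Reagents that add atoms: N-phenylbis(trifluoromethanesulfonimide), O=S(=O)(N(c1ccccc1)S(=O)(=O)C(F)(F)F)C(F)(F)F
Why: Because C9 is quaternary the ketone can enolize only towards C5, and O-sulfonylation of that potassium enolate by PhNTf2 gives the C10(OTf)=C5 enol triflate regiospecifically.

Step 7
Reactants: 12 enol triflate; 13 5-bromo-2-methylpent-2-ene
Product: 15 tert-butyl{[4-{[(1S,6R)-1,6-dimethyl-2-(4-methylpent-3-en-1-yl)cyclohex-2-en-1-yl]methyl}-3,5-bis(methoxymethoxy)phenyl]methoxy}dimethylsilane, via homoprenylmagnesium bromide 14 (not isolated)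
Conditions: 13, Mg, THF, rt; then 12, Fe(acac)3 (5 mol %), THF/NMP, −30 to 0 °C
Reagents that add atoms: none
Why: Iron-catalysed Kumada-type coupling of enol triflates with primary alkyl Grignard reagents is fast at low temperature, is not plagued by β-hydride elimination and tolerates acetal and silyl ethers, so it should forge the C10–C1 bond even beside the quaternary C9.

Step 8
Reactants: 15 diene
Product: 16 tert-butyl{[4-({(1S,6R)-2-[2-((2S)-3,3-dimethyloxiran-2-yl)ethyl]-1,6-dimethylcyclohex-2-en-1-yl}methyl)-3,5-bis(methoxymethoxy)phenyl]methoxy}dimethylsilane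
Conditions: ent-Shi ketone (L-fructose-derived enantiomer, 0.3 equiv), Oxone (2KHSO5·KHSO4·K2SO4), K2CO3, Bu4NHSO4, MeCN/dimethoxymethane/aq. Na2B4O7 buffer (pH 10.5), 0 °C
Reagents that add atoms: Oxone (potassium peroxymonosulfate), [K+].[O-]S(=O)(=O)OO
Why: Shi asymmetric epoxidation: the chiral dioxirane transfers oxygen through a spiro transition state, the enantiomeric ketone giving the S configuration at C3 of an R–CH=CMe2 alkene, and the electron-rich, unhindered prenyl-type alkene should react well before the ring B alkene that is shielded by the quaternary C9.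

Step 9
Reactants: 16 (S)-epoxide
Product: 18 (2S,5S,6R,8aR)-5-(Ar-methyl)-1,1,5,6-tetramethyl-1,2,3,5,6,7,8,8a-octahydronaphthalen-2-ol, via the trimethylsilyl ether 17 (not isolated)
Conditions: Cp2TiCl2 (0.2 equiv), Mn dust, Me3SiCl, 2,4,6-collidine, THF, rt; then K2CO3, MeOH, rt
Reagents that add atoms: none
Why: Cp2TiCl (trivalent titanium, made in the flask from Cp2TiCl2 and Mn) opens the oxirane by electron transfer at the C4–O bond to give the tertiary C4 radical while C3 keeps its oxygen and configuration, the radical adds to C5 of the ring B alkene, and the tertiary C10 radical is then quenched by a second Cp2TiCl with loss of a hydrogen from C1 (mixed disproportionation or β-hydride elimination from the alkyltitanium), which leaves the C1=C10 double bond; Me3SiCl/collidine silylates the titanium alkoxide and returns Cp2TiCl2. The closest known reaction type is the titanocene-mediated radical cyclization of epoxypolyprenes (Nugent–RajanBabu epoxide opening followed by 6-endo closure and alkene-forming termination). Ring A closes in the 6-endo-trig mode, preferred to 5-exo because attack at C10 would build a quaternary carbon between the quaternary C9 and C4 and would give a secondary instead of a tertiary radical. The new stereocentre C5 is set by a chair-like transition state with the C3–O–Ti group equatorial, which places H-3 and H-5 cis as in the target, and the C9 quaternary centre, whose methyl group is pseudoaxial on the opposite face in the half-chair that keeps the C8 methyl equatorial, directs C4 to the same face of C5, so the two control elements should be matched. The step needs the termination to take a hydrogen from C1 and not from C5, which is secured by the open C1 methylene against the tertiary C5–H buried between C4 and C9, and it needs cyclization to outrun trapping of the C4 radical, which is secured by the low standing concentration of Cp2TiCl under the catalytic conditions.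

Step 10
Reactants: 18 tricyclic alcohol
Product: 19 5-(hydroxymethyl)-2-{[(1S,2R,4aR,6S)-6-hydroxy-1,2,5,5-tetramethyl-1,2,3,4,4a,5,6,7-octahydronaphthalen-1-yl]methyl}benzene-1,3-diol
Conditions: HCl (0.5 M in MeOH), 0 °C to rt
Reagents that add atoms: none
Why: Acid-catalysed acetal exchange and silyl ether methanolysis remove both aryl MOM groups and the primary TBS group in one operation, under acid too dilute and too cold to protonate the trisubstituted C1=C10 alkene.

Step 11
Reactants: 19 des-formyl tetraol
Product: 20 2,4-dihydroxy-6-(hydroxymethyl)-3-{[(1S,2R,4aR,6S)-6-hydroxy-1,2,5,5-tetramethyl-1,2,3,4,4a,5,6,7-octahydronaphthalen-1-yl]methyl}benzaldehyde (target)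
Conditions: MgCl2, Et3N, paraformaldehyde, MeCN, reflux; then aq. NH4Cl
Reagents that add atoms: paraformaldehyde (formaldehyde), C=O
Why: Magnesium-mediated ortho-formylation of phenols (Casnati–Skattebøl type): the magnesium phenoxide delivers formaldehyde to its ortho carbon and a second formaldehyde oxidizes the resulting benzylic alkoxide by hydride transfer, and because the two free ring positions of 19 are equivalent by local symmetry, each ortho to one hydroxyl and para to the other, only one mono-aldehyde can form.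

**Compound list**

1 | 3,5-dihydroxybenzyl alcohol | OCc1cc(O)cc(O)c1 | starting material
2 | [3,5-bis(methoxymethoxy)phenyl]methanol | OCc1cc(OCOC)cc(OCOC)c1 | intermediate
3 | tert-butyl{[3,5-bis(methoxymethoxy)phenyl]methoxy}dimethylsilane | CC(C)(C)[Si](C)(C)OCc1cc(OCOC)cc(OCOC)c1 | intermediate
4 | [4-({[tert-butyl(dimethyl)silyl]oxy}methyl)-2,6-bis(methoxymethoxy)phenyl]lithium | [Li]c1c(OCOC)cc(CO[Si](C)(C)C(C)(C)C)cc1OCOC | intermediate (not isolated)
5 | 4-({[tert-butyl(dimethyl)silyl]oxy}methyl)-2,6-bis(methoxymethoxy)benzaldehyde | O=Cc1c(OCOC)cc(CO[Si](C)(C)C(C)(C)C)cc1OCOC | intermediate (not isolated)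
6 | [4-({[tert-butyl(dimethyl)silyl]oxy}methyl)-2,6-bis(methoxymethoxy)phenyl]methanol | OCc1c(OCOC)cc(CO[Si](C)(C)C(C)(C)C)cc1OCOC | intermediate
7 | {[4-(bromomethyl)-3,5-bis(methoxymethoxy)phenyl]methoxy}(tert-butyl)dimethylsilane | BrCc1c(OCOC)cc(CO[Si](C)(C)C(C)(C)C)cc1OCOC | intermediate
8 | 2-methylcyclohex-2-en-1-one | CC1=CCCCC1=O | starting material
9 | bromomagnesium (R)-2,3-dimethylcyclohex-1-en-1-olate | C[C@@H]1CCCC(O[Mg]Br)=C1C | intermediate (not isolated)
10 | (2S,3R)-2-{[4-({[tert-butyl(dimethyl)silyl]oxy}methyl)-2,6-bis(methoxymethoxy)phenyl]methyl}-2,3-dimethylcyclohexan-1-one | C[C@@H]1CCCC(=O)[C@@]1(C)Cc1c(OCOC)cc(CO[Si](C)(C)C(C)(C)C)cc1OCOC | intermediate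
11 | potassium (5R,6S)-6-{[4-({[tert-butyl(dimethyl)silyl]oxy}methyl)-2,6-bis(methoxymethoxy)phenyl]methyl}-5,6-dimethylcyclohex-1-en-1-olate | C[C@@H]1CCC=C([O-])[C@@]1(C)Cc1c(OCOC)cc(CO[Si](C)(C)C(C)(C)C)cc1OCOC.[K+] | intermediate (not isolated)
12 | (5R,6S)-6-{[4-({[tert-butyl(dimethyl)silyl]oxy}methyl)-2,6-bis(methoxymethoxy)phenyl]methyl}-5,6-dimethylcyclohex-1-en-1-yl trifluoromethanesulfonate | C[C@@H]1CCC=C(OS(=O)(=O)C(F)(F)F)[C@@]1(C)Cc1c(OCOC)cc(CO[Si](C)(C)C(C)(C)C)cc1OCOC | intermediate
13 | 5-bromo-2-methylpent-2-ene | CC(C)=CCCBr | starting material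
14 | (4-methylpent-3-en-1-yl)magnesium bromide | CC(C)=CCC[Mg]Br | intermediate (not isolated)
15 | tert-butyl{[4-{[(1S,6R)-1,6-dimethyl-2-(4-methylpent-3-en-1-yl)cyclohex-2-en-1-yl]methyl}-3,5-bis(methoxymethoxy)phenyl]methoxy}dimethylsilane | C[C@@H]1CCC=C(CCC=C(C)C)[C@@]1(C)Cc1c(OCOC)cc(CO[Si](C)(C)C(C)(C)C)cc1OCOC | intermediate
16 | tert-butyl{[4-({(1S,6R)-2-[2-((2S)-3,3-dimethyloxiran-2-yl)ethyl]-1,6-dimethylcyclohex-2-en-1-yl}methyl)-3,5-bis(methoxymethoxy)phenyl]methoxy}dimethylsilane | C[C@@H]1CCC=C(CC[C@@H]2OC2(C)C)[C@@]1(C)Cc1c(OCOC)cc(CO[Si](C)(C)C(C)(C)C)cc1OCOC | intermediate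
17 | tert-butyl{[4-({(1S,2R,4aR,6S)-1,2,5,5-tetramethyl-6-[(trimethylsilyl)oxy]-1,2,3,4,4a,5,6,7-octahydronaphthalen-1-yl}methyl)-3,5-bis(methoxymethoxy)phenyl]methoxy}dimethylsilane | C[C@@H]1CC[C@@H]2C(=CC[C@H](O[Si](C)(C)C)C2(C)C)[C@@]1(C)Cc1c(OCOC)cc(CO[Si](C)(C)C(C)(C)C)cc1OCOC | intermediate (not isolated)
18 | (2S,5S,6R,8aR)-5-{[4-({[tert-butyl(dimethyl)silyl]oxy}methyl)-2,6-bis(methoxymethoxy)phenyl]methyl}-1,1,5,6-tetramethyl-1,2,3,5,6,7,8,8a-octahydronaphthalen-2-ol | C[C@@H]1CC[C@@H]2C(=CC[C@H](O)C2(C)C)[C@@]1(C)Cc1c(OCOC)cc(CO[Si](C)(C)C(C)(C)C)cc1OCOC | intermediate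
19 | 5-(hydroxymethyl)-2-{[(1S,2R,4aR,6S)-6-hydroxy-1,2,5,5-tetramethyl-1,2,3,4,4a,5,6,7-octahydronaphthalen-1-yl]methyl}benzene-1,3-diol | C[C@@H]1CC[C@@H]2C(=CC[C@H](O)C2(C)C)[C@@]1(C)Cc1c(O)cc(CO)cc1O | intermediate
20 | 2,4-dihydroxy-6-(hydroxymethyl)-3-{[(1S,2R,4aR,6S)-6-hydroxy-1,2,5,5-tetramethyl-1,2,3,4,4a,5,6,7-octahydronaphthalen-1-yl]methyl}benzaldehyde | C[C@@H]1CC[C@@H]2C(=CC[C@H](O)C2(C)C)[C@@]1(C)Cc1c(O)cc(CO)c(C=O)c1O | target

**Step count and risks**

Total step count: 11. Longest linear sequence: 11 steps (from 1; the enone 8 and the bromide 13 enter as bought materials at steps 5 and 7).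

Steps most likely to fail:

1. Step 9 (key ring closure). The C10 radical may be quenched at the wrong hydrogen (C5–H, giving the tetrasubstituted alkene) or be reduced, and the hindered 6-endo addition may lose to premature trapping of the C4 radical (allylic alcohol or deoxygenation). The fallback builds a radical leaving group into C1 and sets out from 12.
   - Triflate 12 is methoxycarbonylated (Pd(OAc)2, PPh3, CO, MeOH, Et3N, DMF) to the methyl cyclohexenecarboxylate F1.
   - F1 is reduced (i-Bu2AlH, CH2Cl2, −78 °C) to the allylic alcohol F2.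
   - F2 is converted through its mesylate (MsCl, Et3N) with PhSO2Na in DMF into the allyl phenyl sulfone F3.
   - F3 is deprotonated (n-BuLi, THF, −78 °C) and alkylated with prenyl bromide at the sulfonyl carbon to give the prenylated sulfone F4 (both epimers at C1 are usable).
   - F4 is epoxidized as in step 8 to the (S)-epoxy sulfone F5.
   - F5 is treated with Cp2TiCl (from Cp2TiCl2 and Mn, THF). The same C4 radical forms and adds 6-endo to C5; the C10 radical then expels a phenylsulfonyl radical by β-scission (radical addition–fragmentation of allyl sulfones). This fixes the double bond at C1=C10 whatever the hydrogen selectivity, and the route is rejoined at 18 after aqueous work-up.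

2. Step 5 (tandem conjugate addition–benzylation). Alkylation of the hindered tetrasubstituted enolate by the ortho,ortho-disubstituted, ionization-prone bromide may be slow or O-selective, and diastereoselectivity or enantioselectivity may erode. The fallback replaces the alkylation by an aldol addition and a deoxygenation; it sets out from enolate 9 (generated from 8 as in step 5) and from benzaldehyde 5 (isolated by stopping step 3 before the borohydride addition).
   - Aldol addition at −78 °C gives the β-hydroxy ketone F6, with the quaternary centre again formed anti to the C8 methyl, as a mixture of carbinol epimers.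
   - F6 is converted with 1,1′-thiocarbonyldiimidazole and DMAP into the imidazolyl thiocarbamate F7.
   - Barton–McCombie reduction of F7 (Bu3SnH, AIBN, toluene, 90 °C) removes the benzylic oxygen and rejoins the route at 10.

3. Step 11 (formylation of the unprotected polyol). Conversion may be sluggish, a second formylation may follow, or the intermediate ortho-hydroxymethyl phenol may be captured by the neighbouring benzylic alcohol. The fallback sets out from 18 and formylates by lithiation before the phenols are freed.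
   - 18 is desilylated (Bu4NF, THF) to the diol F8.
   - Alkoxide-assisted directed ortho-lithiation of F8 (n-BuLi in excess, TMEDA, THF/hexane, 0 °C; the position between CH2OLi and OMOM is the only aromatic C–H) and DMF quench give the bis-MOM aldehyde F9.
   - Mild hydrolysis of the two MOM ethers of F9 (dilute aq. HCl, THF, rt) rejoins the route at 20.

**Further compounds**

F1 | step 9 | methyl (5R,6S)-6-{[4-({[tert-butyl(dimethyl)silyl]oxy}methyl)-2,6-bis(methoxymethoxy)phenyl]methyl}-5,6-dimethylcyclohex-1-ene-1-carboxylate | C[C@@H]1CCC=C(C(=O)OC)[C@@]1(C)Cc1c(OCOC)cc(CO[Si](C)(C)C(C)(C)C)cc1OCOC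
F2 | step 9 | [(5R,6S)-6-{[4-({[tert-butyl(dimethyl)silyl]oxy}methyl)-2,6-bis(methoxymethoxy)phenyl]methyl}-5,6-dimethylcyclohex-1-en-1-yl]methanol | C[C@@H]1CCC=C(CO)[C@@]1(C)Cc1c(OCOC)cc(CO[Si](C)(C)C(C)(C)C)cc1OCOC
F3 | step 9 | tert-butyl{[4-({(1S,6R)-1,6-dimethyl-2-[(phenylsulfonyl)methyl]cyclohex-2-en-1-yl}methyl)-3,5-bis(methoxymethoxy)phenyl]methoxy}dimethylsilane | C[C@@H]1CCC=C(CS(=O)(=O)c2ccccc2)[C@@]1(C)Cc1c(OCOC)cc(CO[Si](C)(C)C(C)(C)C)cc1OCOC
F4 | step 9 | tert-butyl{[4-({(1S,6R)-1,6-dimethyl-2-[4-methyl-1-(phenylsulfonyl)pent-3-en-1-yl]cyclohex-2-en-1-yl}methyl)-3,5-bis(methoxymethoxy)phenyl]methoxy}dimethylsilane (epimers at the sulfonyl carbon) | C[C@@H]1CCC=C(C(CC=C(C)C)S(=O)(=O)c2ccccc2)[C@@]1(C)Cc1c(OCOC)cc(CO[Si](C)(C)C(C)(C)C)cc1OCOC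
F5 | step 9 | tert-butyl{[4-({(1S,6R)-2-[2-((2S)-3,3-dimethyloxiran-2-yl)-1-(phenylsulfonyl)ethyl]-1,6-dimethylcyclohex-2-en-1-yl}methyl)-3,5-bis(methoxymethoxy)phenyl]methoxy}dimethylsilane (epimers at the sulfonyl carbon) | C[C@@H]1CCC=C(C(C[C@@H]2OC2(C)C)S(=O)(=O)c3ccccc3)[C@@]1(C)Cc1c(OCOC)cc(CO[Si](C)(C)C(C)(C)C)cc1OCOC
F6 | step 5 | (2R,3R)-2-{[4-({[tert-butyl(dimethyl)silyl]oxy}methyl)-2,6-bis(methoxymethoxy)phenyl](hydroxy)methyl}-2,3-dimethylcyclohexan-1-one (carbinol epimers) | C[C@@H]1CCCC(=O)[C@@]1(C)C(O)c1c(OCOC)cc(CO[Si](C)(C)C(C)(C)C)cc1OCOC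
F7 | step 5 | O-{[4-({[tert-butyl(dimethyl)silyl]oxy}methyl)-2,6-bis(methoxymethoxy)phenyl][(1R,2R)-1,2-dimethyl-6-oxocyclohexyl]methyl} 1H-imidazole-1-carbothioate (carbinol epimers) | C[C@@H]1CCCC(=O)[C@@]1(C)C(OC(=S)n2ccnc2)c1c(OCOC)cc(CO[Si](C)(C)C(C)(C)C)cc1OCOC
F8 | step 11 | (2S,5S,6R,8aR)-5-{[4-(hydroxymethyl)-2,6-bis(methoxymethoxy)phenyl]methyl}-1,1,5,6-tetramethyl-1,2,3,5,6,7,8,8a-octahydronaphthalen-2-ol | C[C@@H]1CC[C@@H]2C(=CC[C@H](O)C2(C)C)[C@@]1(C)Cc1c(OCOC)cc(CO)cc1OCOC
F9 | step 11 | 6-(hydroxymethyl)-3-{[(1S,2R,4aR,6S)-6-hydroxy-1,2,5,5-tetramethyl-1,2,3,4,4a,5,6,7-octahydronaphthalen-1-yl]methyl}-2,4-bis(methoxymethoxy)benzaldehyde | C[C@@H]1CC[C@@H]2C(=CC[C@H](O)C2(C)C)[C@@]1(C)Cc1c(OCOC)cc(CO)c(C=O)c1OCOC
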